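## Compound numbering

1 methyl 3-oxopentanoate; 2 (E)-4-methoxycinnamaldehyde; 3 Michael adduct keto aldehyde (not isolated); 4 cyclohexenone keto ester; 5 dienyl triflate; 6 4-ethynylanisole; 7 dienyne ester; 8 aromatised benzoate; 9 phenyllithium; 10 benzophenone; 11 4-bromoanisole; 12 4-methoxyphenyllithium (not isolated); 13 triarylcarbinol; 14 selaginellin A.

## Analysis of the target

Selaginellin A (14) is built around one benzene ring, ring A, with four contiguous substituents: methyl at C1, a (4-hydroxyphenyl)ethynyl group at C2, a diarylmethylene carbon at C3 and a 4-hydroxyphenyl group at C4. Only C5 and C6 carry hydrogen. The carbon on C3 is the exocyclic terminus of a para-quinone methide: it is doubly bonded to a cyclohexa-2,5-dien-4-one ring and also carries an unsubstituted phenyl group. There is no stereogenic centre, and the dienone ring is symmetric, so the exocyclic double bond has no E/Z isomers. The quinone methide is an electrophile that adds water, alcohols and hydride, so it has to be unveiled last, from a triarylcarbinol whose para-oxygenated ring can lose water. The diarylalkyne rules out hydrogenolysis and limits long exposure to strong electrophiles, and the two free phenols call for protection that comes off in the same final operation. The real difficulty is the 1,2,3,4-substitution pattern of ring A: every substituent is flanked, and the C2 alkyne sits between the methyl group and the triaryl-substituted carbon. The strategy rests on ring A itself. C3, C2 and C1 with its methyl group correspond to the ester-bearing carbon, the ketone carbon and the ethyl group of a 3-oxopentanoate, and C4, C5 and C6 correspond to the beta-carbon, alpha-carbon and carbonyl carbon of a cinnamaldehyde. The ring can therefore be assembled with all four substituents, or their precursors, already in place.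

## Retrosynthetic reasoning

Selaginellin A (14) is traced to the tris(methyl ether) carbinol 13. The three O–methyl bonds and the formal C=C of the quinone methide are the last bonds to be made or broken, because the quinone methide cannot survive organometallic steps. A single Lewis-acid O-demethylation that also ionises the carbinol should deliver the target, with dehydration following on work-up.

Carbinol 13 is cut at the bond between the carbinol carbon and its 4-methoxyphenyl ring, giving benzophenone 10 and 4-methoxyphenyllithium (12), made in the flask from 4-bromoanisole (11). Introducing the two different aryl groups one after the other is what the unsymmetrical triaryl carbon requires. The forward step is a 1,2-addition to a flanked diaryl ketone.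

Benzophenone 10 is cut at the carbonyl–phenyl bond, giving methyl benzoate 8 and phenyllithium (9). The ring A C3 carbon thus arrives as an ester carbon at the correct oxidation level. The forward step must stop after one acyl substitution.

Benzoate 8 is traced to the dihydro compound 7 by formal addition of two hydrogens at ring A C4 and C5. No skeletal bond is cut. This retro-aromatisation turns a crowded tetrasubstituted arene into a cyclohexa-1,3-diene that can be made by carbonyl chemistry. The forward step is a single dehydrogenation.

Dienyne 7 is cut at the ring A C2–C(sp) bond, giving dienyl triflate 5 and 4-ethynylanisole (6). Cutting here places the coupling on an enol triflate activated by the adjacent ester, not on an aryl electrophile between two ortho substituents. The forward step is a palladium/copper alkynylation.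

Triflate 5 is traced to the cyclic beta-keto ester 4 by cutting the O–S bond. The C2 oxygen, needed to build the ring, becomes the leaving group for the alkyne. The forward step must enolise toward the ester-bearing carbon only.

Cyclohexenone 4 is cut at ring A C3–C4 and C1=C6, giving methyl 3-oxopentanoate (1) and (E)-4-methoxycinnamaldehyde (2), with keto aldehyde 3 as the intermediate. These two cuts are chosen because they return two purchasable compounds and place methyl, oxygen, ester and aryl at C1 to C4 without any regiochemical choice on an aromatic ring. The forward reaction is a conjugate addition followed by an aldol condensation in one flask.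

## Alternatives that were turned down

Alternative 1: Ring A is cut at C1–C2 and C3–C4 into 6-(4-methoxyphenyl)-3-methyl-2H-pyran-2-one (A1) and 5-(4-methoxyphenyl)-1-phenylpenta-2,4-diyn-1-one (A2).
- Forward key step: heating adds the pyrone diene across the carbonyl-conjugated triple bond of A2, and decarboxylative cycloreversion in the same operation gives the benzophenone A3, which is identical with compound 10.
- For it: it is the most convergent plan. The benzoyl group and the arylethynyl group arrive already attached at C3 and C2, so triflation, alkynylation, aromatisation and the ester-to-ketone step all disappear. On step economy after ring formation it is stronger than the chosen route.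
- Against it: pyrone cycloadditions of this kind need high temperatures. A2 is a doubly unsaturated ynone that is prone to polymerisation and conjugate addition and offers a second alkyne to the diene. The orientation rests only on polarisation, with the methyl-bearing pyrone carbon having to bond to the alkyne carbon remote from the carbonyl, and the wrong orientation would exchange benzoyl and alkynyl on ring A. Neither A1 nor A2 is purchasable, and each needs a few steps.
- Comparison: the chosen annulation gives positional certainty, since every ring A substituent is traced to one atom of 1 or 2, and it runs at ambient to moderate temperature from bulk chemicals.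

Alternative 2: Ring A is cut into three alkynes: the ester-tethered diyne but-2-yn-1-yl 3-(4-methoxyphenyl)prop-2-ynoate (A4) and acetylene (A5).
- Forward key step: a monovalent rhodium catalyst, RhCl(PPh3)3, cyclotrimerises them to the phthalide 7-(4-methoxyphenyl)-4-methylisobenzofuran-1(3H)-one (A6), forming C2–C3, C4–C5 and C6–C1.
- For it: three ring bonds form at once. The tether fixes the relative positions of methyl, aryl and the two carbon substituents. A4 comes from a single esterification. The lactone carbonyl at C3 is better suited than an open ester to accepting two different aryl nucleophiles one at a time, and on this point it is stronger than the chosen route.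
- Against it: the C2 substituent emerges as an sp3 CH2–O carbon. Turning it into the arylethynyl group needs oxidation to the aldehyde, one-carbon homologation to a terminal alkyne and an arylation, all next to a ketone or carbinol that tends to close onto the neighbouring carbon as a lactol or isobenzofuran. Gaseous A5 must also outcompete self-condensation of A4.
- Comparison: in the chosen route the C2 heteroatom sits directly on the ring as a ketone oxygen and becomes the alkyne in two operations. The plan is shorter overall and carries no homologation.

Alternative 3: The C5–C6 bond is cut, giving the triene 3-[1-(4-methoxyphenyl)ethenyl]-4-(prop-1-en-2-yl)furan-2(5H)-one (A7).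
- Forward key step: thermal disrotatory six-electron electrocyclisation closes the carbocycle to 7-(4-methoxyphenyl)-4-methyl-5,6-dihydroisobenzofuran-1(3H)-one (A8), which would be dehydrogenated to A6.
- For it: the key step needs no reagent and is fully atom-economic. The central double bond is locked cis in the butenolide, and the connectivity of the triene leaves no regiochemical question. On reagent economy in the ring-forming step it matches the chosen route.
- Against it: A7 needs two different alkenyl groups on adjacent butenolide carbons, which means a differentiated dihalo or halo/triflyloxy butenolide and two alkenyl metal partners. A8 still needs dehydrogenation, and then the whole CH2–O-to-alkyne sequence of alternative 2 follows.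
- Comparison: this is the longest of the four plans. The chosen route also passes through a partly saturated ring A that needs one dehydrogenation, but it reaches that stage in one step from purchased materials and with the C2 oxygen placed for direct alkynylation.

Key step: step 1

Remark on the chemistry: the (S)-configured aminocatalyst is chosen because its bulk directs conjugate addition; the descriptors below are those of the expected major enantiomer, the spatial arrangement at the aryl-bearing carbon is the same in 3, 4, 5 and 7 (the descriptor changes from R to S at 5 only through a change in substituent priority), and the sense of induction is immaterial because both centres are removed by step 4.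

## Route

Step 1
Reactants: 1 methyl 3-oxopentanoate; 2 (E)-4-methoxycinnamaldehyde
Product: 4 methyl (1S,6R)-6-(4-methoxyphenyl)-3-methyl-2-oxocyclohex-3-ene-1-carboxylate (trans, in equilibrium with its enol), via Michael adduct keto aldehyde 3 (not isolated)
Conditions: (S)-α,α-diphenylprolinol trimethylsilyl ether (10 mol %), PhCO2H (10 mol %), toluene, rt; then p-TsOH·H2O (20 mol %), 60 °C
Reagents that add atoms: none
Why: Condensation of the secondary amine with 2 gives an (E)-iminium ion whose beta-carbon is attacked by the enol of 1 through its C2 methylene, the only doubly activated carbon, which forms the ring A C3–C4 bond and, after hydrolysis of the enamine, releases keto aldehyde 3. Acid then promotes enolisation of the ethyl ketone toward its methylene, which adds to the aldehyde in a 6-(enolendo)-exo-trig aldol closure, and dehydration of the aldol gives the conjugated ring A C1=C6 double bond of enone 4. The closest known reaction type is the aminocatalysed domino Michael–aldol condensation (Robinson-type annulation) of beta-keto esters with enals to cyclohexenones. The benzylic stereocentre is set in the conjugate addition, where the diphenyl(silyloxy)methyl group of the catalyst covers one face of the iminium ion so that attack occurs on the open face, and the enolisable ester-bearing centre settles under thermodynamic control trans to the aryl group. The step needs only constitutional selectivity: 1,4- rather than 1,2-addition is secured by the bulky amine, whose iminium carbon is shielded, and by the soft stabilised nucleophile. The direction of the aldol is fixed by ring size, since closure from the methine between the carbonyl groups onto the aldehyde, or from the aldehyde alpha-carbon onto the ketone, would give four-membered rings. A methyl ester is used so that the acid treatment does not trigger decarboxylation, and both stereocentres disappear by step 4, so their control is a bonus and not a requirement.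

Step 2
Reactants: 4 methyl (1S,6R)-6-(4-methoxyphenyl)-3-methyl-2-oxocyclohex-3-ene-1-carboxylate
Product: 5 methyl (6S)-6-(4-methoxyphenyl)-3-methyl-2-{[(trifluoromethyl)sulfonyl]oxy}cyclohexa-1,3-diene-1-carboxylate
Conditions: Tf2O, i-Pr2NEt, CH2Cl2, −78 → 0 °C
Reagents that add atoms: trifluoromethanesulfonic anhydride (Tf2O), O=S(=O)(OS(=O)(=O)C(F)(F)F)C(F)(F)F
Why: The proton between ketone and ester is by far the most acidic, so the amine base generates the ester-conjugated enolate and its oxygen is sulfonylated (enol triflation of a cyclic beta-keto ester); the remote CH2 and the aryl-bearing centre are not touched.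

Step 3
Reactants: 5 methyl (6S)-6-(4-methoxyphenyl)-3-methyl-2-{[(trifluoromethyl)sulfonyl]oxy}cyclohexa-1,3-diene-1-carboxylate; 6 4-ethynylanisole
Product: 7 methyl (6S)-6-(4-methoxyphenyl)-2-[(4-methoxyphenyl)ethynyl]-3-methylcyclohexa-1,3-diene-1-carboxylate
Conditions: PdCl2(PPh3)2 (5 mol %), CuI (10 mol %), Et3N, THF, rt
Reagents that add atoms: none
Why: Sonogashira coupling: zerovalent palladium formed in situ inserts readily into the C–O bond of an enol triflate activated by the beta-ester, the copper acetylide of 6 transmetalates, and reductive elimination forms the ring A C2–C(sp) bond; the linear alkyne tolerates the two flanking groups.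

Step 4
Reactants: 7 methyl (6S)-6-(4-methoxyphenyl)-2-[(4-methoxyphenyl)ethynyl]-3-methylcyclohexa-1,3-diene-1-carboxylate
Product: 8 methyl 6-(4-methoxyphenyl)-2-[(4-methoxyphenyl)ethynyl]-3-methylbenzoate
Conditions: DDQ, toluene, 80 °C
Reagents that add atoms: none
Why: Quinone dehydrogenation (oxidative aromatisation): DDQ abstracts hydride from the ring CH that is both benzylic to the anisyl group and allylic to the diene, and proton loss from the neighbouring CH2 completes ring A; aromatisation drives the step, and the alkyne, the ester and the aryl methyl group have no comparably activated C–H bond.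

Step 5
Reactants: 8 methyl 6-(4-methoxyphenyl)-2-[(4-methoxyphenyl)ethynyl]-3-methylbenzoate; 9 phenyllithium
Product: 10 [6-(4-methoxyphenyl)-2-[(4-methoxyphenyl)ethynyl]-3-methylphenyl](phenyl)methanone
Conditions: PhLi (1.05 equiv), THF, −78 °C; aq. NH4Cl at −78 °C
Reagents that add atoms: none
Why: Nucleophilic acyl substitution of an ester by an aryllithium; a second addition would have to build a triarylmethoxide on a 2,6-disubstituted ring, far more congested than the first tetrahedral intermediate, so one equivalent at low temperature with a cold quench should hold the reaction at the ketone.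

Step 6
Reactants: 10 [6-(4-methoxyphenyl)-2-[(4-methoxyphenyl)ethynyl]-3-methylphenyl](phenyl)methanone; 11 4-bromoanisole
Product: 13 rac-{6-(4-methoxyphenyl)-2-[(4-methoxyphenyl)ethynyl]-3-methylphenyl}(4-methoxyphenyl)(phenyl)methanol, via 4-methoxyphenyllithium 12 (not isolated)
Conditions: 11, n-BuLi, THF, −78 °C; then 10, −78 → 0 °C; aq. NH4Cl
Reagents that add atoms: none
Why: Bromine–lithium exchange gives 12, which undergoes 1,2-addition to the diaryl ketone; a small, strongly nucleophilic aryllithium in excess and at higher temperature than in step 5 is suited to the flanked carbonyl, and the new carbinol centre forms as a racemate that becomes planar again in step 7.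

Step 7
Reactants: 13 rac-{6-(4-methoxyphenyl)-2-[(4-methoxyphenyl)ethynyl]-3-methylphenyl}(4-methoxyphenyl)(phenyl)methanol
Product: 14 selaginellin A, 4-{[6-(4-hydroxyphenyl)-2-[(4-hydroxyphenyl)ethynyl]-3-methylphenyl](phenyl)methylidene}cyclohexa-2,5-dien-1-one
Conditions: BBr3 (excess), CH2Cl2, −78 °C → rt; then H2O
Reagents that add atoms: none
Why: BBr3 cleaves the three aryl methyl ethers by bromide attack on the boron-activated O-methyl groups and ionises the tertiary carbinol to a triaryl cation; on aqueous work-up the cation bearing a para-hydroxyphenyl ring loses a proton to give the para-quinone methide (Lewis-acid O-demethylation with fuchsone formation), so deprotection and dehydration are one operation.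

## Compound list

1 | methyl 3-oxopentanoate | CCC(=O)CC(=O)OC | starting material
2 | (E)-4-methoxycinnamaldehyde | COc1ccc(/C=C/C=O)cc1 | starting material
3 | methyl 2-[(1R)-1-(4-methoxyphenyl)-3-oxopropyl]-3-oxopentanoate (epimers at C2, not isolated) | CCC(=O)C(C(=O)OC)[C@@H](CC=O)c1ccc(OC)cc1 | intermediate
4 | methyl (1S,6R)-6-(4-methoxyphenyl)-3-methyl-2-oxocyclohex-3-ene-1-carboxylate (trans) | COC(=O)[C@@H]1C(=O)C(C)=CC[C@H]1c1ccc(OC)cc1 | intermediate
5 | methyl (6S)-6-(4-methoxyphenyl)-3-methyl-2-{[(trifluoromethyl)sulfonyl]oxy}cyclohexa-1,3-diene-1-carboxylate | COC(=O)C1=C(OS(=O)(=O)C(F)(F)F)C(C)=CC[C@H]1c1ccc(OC)cc1 | intermediate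
6 | 4-ethynylanisole (1-ethynyl-4-methoxybenzene) | C#Cc1ccc(OC)cc1 | starting material
7 | methyl (6S)-6-(4-methoxyphenyl)-2-[(4-methoxyphenyl)ethynyl]-3-methylcyclohexa-1,3-diene-1-carboxylate | COC(=O)C1=C(C#Cc2ccc(OC)cc2)C(C)=CC[C@H]1c1ccc(OC)cc1 | intermediate
8 | methyl 6-(4-methoxyphenyl)-2-[(4-methoxyphenyl)ethynyl]-3-methylbenzoate | COC(=O)c1c(-c2ccc(OC)cc2)ccc(C)c1C#Cc1ccc(OC)cc1 | intermediate
9 | phenyllithium (commercial solution) | [Li]c1ccccc1 | starting material
10 | [6-(4-methoxyphenyl)-2-[(4-methoxyphenyl)ethynyl]-3-methylphenyl](phenyl)methanone | Cc1ccc(-c2ccc(OC)cc2)c(C(=O)c2ccccc2)c1C#Cc1ccc(OC)cc1 | intermediate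
11 | 4-bromoanisole | COc1ccc(Br)cc1 | starting material
12 | 4-methoxyphenyllithium (not isolated) | [Li]c1ccc(OC)cc1 | intermediate
13 | rac-{6-(4-methoxyphenyl)-2-[(4-methoxyphenyl)ethynyl]-3-methylphenyl}(4-methoxyphenyl)(phenyl)methanol | Cc1ccc(-c2ccc(OC)cc2)c(C(O)(c2ccccc2)c2ccc(OC)cc2)c1C#Cc1ccc(OC)cc1 | intermediate
14 | selaginellin A | Cc1ccc(-c2ccc(O)cc2)c(C(=C2C=CC(=O)C=C2)c2ccccc2)c1C#Cc1ccc(O)cc1 | target

## Step count and least certain steps

Total step count: 7. Longest linear sequence: 7 steps, from 1 and 2 to 14; compounds 6, 9 and 11 are purchased and enter directly.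

Step 1 (key step).
- Risk: competing 1,2-addition of the keto ester to the aldehyde (Knoevenagel condensation followed by oxa-electrocyclisation), diversion of adduct 3 through its cyclic hemiacetal into dehydration toward a pyran instead of carbocyclisation, and a sluggish aldol because the nucleophilic carbon is the methylene of an ethyl ketone.
- Fallback, setting out from 1: Knoevenagel condensation with 4-methoxybenzaldehyde (piperidine, AcOH, toluene, water removal) would give methyl 2-(4-methoxybenzylidene)-3-oxopentanoate F1. Thermal inverse-demand hetero-Diels–Alder reaction of its oxadiene with ethyl vinyl ether would give methyl 2-ethoxy-6-ethyl-4-(4-methoxyphenyl)-3,4-dihydro-2H-pyran-5-carboxylate F2. Aqueous acid (p-TsOH, wet acetone, then toluene, 60 °C) would unmask racemic 3 and close it by the same aldol condensation. The route is rejoined at 4 as the racemate, which is of no consequence. Here ring A C3–C4 is made by the condensation and C4–C5 by the cycloaddition, so 1,2- versus 1,4-selectivity no longer arises.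

Step 3.
- Risk: slow oxidative addition at the flanked, tetrasubstituted enol triflate, which would let oxidative homocoupling of 6 and S–O cleavage back to 4 take over.
- Fallback, setting out from 4: dehydrogenation (DDQ, 1,4-dioxane, heat) would give the salicylate methyl 2-hydroxy-6-(4-methoxyphenyl)-3-methylbenzoate F3. Triflation of the phenol (Tf2O, pyridine, CH2Cl2, 0 °C) would give methyl 6-(4-methoxyphenyl)-3-methyl-2-{[(trifluoromethyl)sulfonyl]oxy}benzoate F4. Copper-free alkynylation with 6 under a bulky biarylphosphine-ligated palladium catalyst (PdCl2(MeCN)2, XPhos, Cs2CO3, MeCN, 80 °C) would rejoin the route at 8. Aromatisation then precedes coupling, and the ortho-ester activates the aryl triflate.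

Step 5.
- Risk: over-addition of a second phenyl group once the tetrahedral intermediate collapses before the quench, or, at the other extreme, no addition at −78 °C because of the two ortho substituents, with loss of selectivity on warming.
- Fallback, setting out from 8: reduction (i-Bu2AlH, CH2Cl2, −78 → 0 °C) would give {6-(4-methoxyphenyl)-2-[(4-methoxyphenyl)ethynyl]-3-methylphenyl}methanol F5. Oxidation with Dess–Martin periodinane would give 6-(4-methoxyphenyl)-2-[(4-methoxyphenyl)ethynyl]-3-methylbenzaldehyde F6. Addition of PhMgBr (THF, 0 °C) would give rac-{6-(4-methoxyphenyl)-2-[(4-methoxyphenyl)ethynyl]-3-methylphenyl}(phenyl)methanol F7. A second Dess–Martin oxidation rejoins the route at 10. Each addition is then to an aldehyde and cannot go twice.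

Step 7.
- Risk: intramolecular Friedel–Crafts capture of the triaryl cation by the neighbouring C4 aryl ring (closure to a 9,9-diarylfluorene), addition of HBr across the alkyne on prolonged exposure, and incomplete demethylation.
- Fallback, setting out from 10: demethylation at the ketone stage, where no cation can form (BBr3, CH2Cl2, −78 → 0 °C), would give [6-(4-hydroxyphenyl)-2-[(4-hydroxyphenyl)ethynyl]-3-methylphenyl](phenyl)methanone F8. Silylation (TBSCl, imidazole, DMF) would give [6-{4-[(tert-butyldimethylsilyl)oxy]phenyl}-2-({4-[(tert-butyldimethylsilyl)oxy]phenyl}ethynyl)-3-methylphenyl](phenyl)methanone F9. Addition of the aryllithium made from purchased (4-bromophenoxy)(tert-butyl)dimethylsilane and n-BuLi would give rac-[6-{4-[(tert-butyldimethylsilyl)oxy]phenyl}-2-({4-[(tert-butyldimethylsilyl)oxy]phenyl}ethynyl)-3-methylphenyl]{4-[(tert-butyldimethylsilyl)oxy]phenyl}(phenyl)methanol F10. Fluoride desilylation (n-Bu4NF, THF, 0 °C) followed by dilute aqueous acid would dehydrate the triphenol carbinol and rejoin the route at 14. The final unveiling then needs no strong Lewis acid.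

## Further compounds

F1 | step 1 | methyl 2-(4-methoxybenzylidene)-3-oxopentanoate (E/Z mixture) | CCC(=O)C(=Cc1ccc(OC)cc1)C(=O)OC
F2 | step 1 | methyl 2-ethoxy-6-ethyl-4-(4-methoxyphenyl)-3,4-dihydro-2H-pyran-5-carboxylate (racemic, mixture of diastereomers) | CCOC1CC(c2ccc(OC)cc2)C(C(=O)OC)=C(CC)O1
F3 | step 3 | methyl 2-hydroxy-6-(4-methoxyphenyl)-3-methylbenzoate | COC(=O)c1c(O)c(C)ccc1-c1ccc(OC)cc1
F4 | step 3 | methyl 6-(4-methoxyphenyl)-3-methyl-2-{[(trifluoromethyl)sulfonyl]oxy}benzoate | COC(=O)c1c(OS(=O)(=O)C(F)(F)F)c(C)ccc1-c1ccc(OC)cc1
F5 | step 5 | {6-(4-methoxyphenyl)-2-[(4-methoxyphenyl)ethynyl]-3-methylphenyl}methanol | Cc1ccc(-c2ccc(OC)cc2)c(CO)c1C#Cc1ccc(OC)cc1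
F6 | step 5 | 6-(4-methoxyphenyl)-2-[(4-methoxyphenyl)ethynyl]-3-methylbenzaldehyde | Cc1ccc(-c2ccc(OC)cc2)c(C=O)c1C#Cc1ccc(OC)cc1
F7 | step 5 | rac-{6-(4-methoxyphenyl)-2-[(4-methoxyphenyl)ethynyl]-3-methylphenyl}(phenyl)methanol | Cc1ccc(-c2ccc(OC)cc2)c(C(O)c2ccccc2)c1C#Cc1ccc(OC)cc1
F8 | step 7 | [6-(4-hydroxyphenyl)-2-[(4-hydroxyphenyl)ethynyl]-3-methylphenyl](phenyl)methanone | Cc1ccc(-c2ccc(O)cc2)c(C(=O)c2ccccc2)c1C#Cc1ccc(O)cc1
F9 | step 7 | [6-{4-[(tert-butyldimethylsilyl)oxy]phenyl}-2-({4-[(tert-butyldimethylsilyl)oxy]phenyl}ethynyl)-3-methylphenyl](phenyl)methanone | Cc1ccc(-c2ccc(O[Si](C)(C)C(C)(C)C)cc2)c(C(=O)c2ccccc2)c1C#Cc1ccc(O[Si](C)(C)C(C)(C)C)cc1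
F10 | step 7 | rac-[6-{4-[(tert-butyldimethylsilyl)oxy]phenyl}-2-({4-[(tert-butyldimethylsilyl)oxy]phenyl}ethynyl)-3-methylphenyl]{4-[(tert-butyldimethylsilyl)oxy]phenyl}(phenyl)methanol | Cc1ccc(-c2ccc(O[Si](C)(C)C(C)(C)C)cc2)c(C(O)(c2ccccc2)c2ccc(O[Si](C)(C)C(C)(C)C)cc2)c1C#Cc1ccc(O[Si](C)(C)C(C)(C)C)cc1
A1 | alternative 1 | 6-(4-methoxyphenyl)-3-methyl-2H-pyran-2-one | Cc1ccc(-c2ccc(OC)cc2)oc1=O
A2 | alternative 1 | 5-(4-methoxyphenyl)-1-phenylpenta-2,4-diyn-1-one | O=C(C#CC#Cc1ccc(OC)cc1)c1ccccc1
A3 | alternative 1 | [6-(4-methoxyphenyl)-2-[(4-methoxyphenyl)ethynyl]-3-methylphenyl](phenyl)methanone | Cc1ccc(-c2ccc(OC)cc2)c(C(=O)c2ccccc2)c1C#Cc1ccc(OC)cc1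
A4 | alternative 2 | but-2-yn-1-yl 3-(4-methoxyphenyl)prop-2-ynoate | CC#CCOC(=O)C#Cc1ccc(OC)cc1
A5 | alternative 2 | acetylene (ethyne) | C#C
A6 | alternative 2 | 7-(4-methoxyphenyl)-4-methylisobenzofuran-1(3H)-one | Cc1ccc(-c2ccc(OC)cc2)c2c1COC2=O
A7 | alternative 3 | 3-[1-(4-methoxyphenyl)ethenyl]-4-(prop-1-en-2-yl)furan-2(5H)-one | C=C(C)C1=C(C(=C)c2ccc(OC)cc2)C(=O)OC1
A8 | alternative 3 | 7-(4-methoxyphenyl)-4-methyl-5,6-dihydroisobenzofuran-1(3H)-one | CC1=C2COC(=O)C2=C(c2ccc(OC)cc2)CC1
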